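The readings are simulated with made-up constants, and the scatter is random.

If the complex with three exchanged halves many times within the time allowed, the flask holds most of it at a peak and not at the end, so two times count: the time allowed and the fall half-life.

in all of them: starting complex 20 mM; gas 10 mM (held)
- cedar: the very flask that is asked about, followed so far
- flask: time 30 h

cedar run (percent of the starting complex charged)

| time / h | complex with three exchanged / % |
|---|---|
| 0.833 | 3.8 |
| 1.00 | 6.1 |
| 1.50 | 15.4 |
| 2.00 | 25.9 |
| 3.00 | 29.9 |
| 4.00 | 30.3 |
| 6.00 | 18.5 |

(each reading ± 1 percentage point)

- what was read earlier has a scatter of 1 percentage point, one standard deviation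
- at the start none of the gas is in solution

- the moment within 30 h at which there is most complex with three exchanged
- the amount of complex with three exchanged, in percent of the starting complex charged, at that time

The flask's reading falls from 30.3 % at 4.00 h to 18.5 % at 6.00 h, so the fall half-life, the time in which the falling reading halves, reads 2.81 h. The 30 h allowed hold 10.7 of these. Carried on from the last reading, the share at the end comes to 0.0497 % of the charge, less than the 30.3 % already read. Put back into the question, that answer sends the maximum to the peak, between 3.00 h and 4.00 h, where the two readings agree within a scatter of 1 percentage point. The reckoning therefore commits to 3.50 h and about 30.1 %.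

The forecast gives 3.5 h and 31 %, holding that “the maximum lies between them”.

The flask peaks at 3.32 h with 31.2 %.

    starting complex + incoming ligand → leaving ligand + complex with one exchanged (k = 0.0223 M⁻¹ s⁻¹)
    complex with one exchanged + incoming ligand → leaving ligand + complex with two exchanged (k = 0.0610 M⁻¹ s⁻¹)
    complex with two exchanged + incoming ligand → leaving ligand + complex with three exchanged (k = 0.0241 M⁻¹ s⁻¹)
    complex with three exchanged + incoming ligand → leaving ligand + complex with four exchanged (k = 0.0176 M⁻¹ s⁻¹)
    gas ⇌ incoming ligand, rate k5*(csat - [incoming ligand]) (kL = 0.0100 s⁻¹)

The species asked about has a half-life of 1.1 h by the step into complex with four exchanged at 1.88 h, short against 30 h, and the flask holds 0 % of it at 30.0 h. Carried on from the last reading, the fall half-life gives 2.01 % at 15.0 h where the flask holds 0.165 %, and 4.21 % for the neighbour flask left until 12 h, which holds 0.927 %.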